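**Retrosynthetic overview**
- The target is the syn (3R,5S)-diacetate of 1-(4-hydroxy-3-methoxyphenyl)dodecane-3,5-diol. Both acetates and the free phenol come from the triol by peracetylation and selective cleavage of the aryl acetate.
- The strategy rests on C1, the benzylic CH2 on the 4-oxy-3-methoxyphenyl ring. C1 is carried as an aryl ketone, which makes C3 the β-carbon of an enone, and is later returned to CH2 by hydrogenolysis. The syn C3/C5 dioxygen pair maps onto one six-membered 1,3-dioxane ring.
- Key disconnection: the C3–O bond, made by hemiacetal oxa-Michael addition of the C5 hydroxyl and acetaldehyde onto the (2E,5S)-aryl enone. The temporary 1,3-dioxane is the only ring formed.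
- The enone C2=C3 bond comes from cross-metathesis of (S)-undec-1-en-4-ol with an aryl vinyl ketone made from O-benzylvanillin. C5 is set by Brown allylboration of octanal.

Key step: step 5

Remark: with the C1 carbonyl present, the C3 geometry of the target carries the descriptor S, so the ketone intermediates are (3S,5S) and the deoxygenated compounds are (3R,5S).
Remark: the allylborane is assumed to be available as a commercial pentane solution of the enantiomer derived from (−)-α-pinene, whose isopinocampheyl groups are (1S,2R,3S,5S).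

**Step 1**
Reactants: 1 octanal; 2 (+)-B-allyldiisopinocampheylborane
Product: 4 (S)-undec-1-en-4-ol, via borinate ester 3 (not isolated)
Conditions: Et2O, −78 °C → rt; then 3 M NaOH, 30% H2O2, 0 °C → rt
Reagents that add atoms: none
Why: Brown allylboration through a closed six-membered chair transition state, in which the isopinocampheyl groups derived from (−)-α-pinene should direct allyl transfer to the Re face of octanal and so set C5 as S.

**Step 2**
Reactants: 5 O-benzylvanillin (4-benzyloxy-3-methoxybenzaldehyde); 6 vinylmagnesium bromide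
Product: 7 rac-1-(4-benzyloxy-3-methoxyphenyl)prop-2-en-1-ol
Conditions: THF, 0 °C; then H2O
Reagents that add atoms: none
Why: Grignard 1,2-addition to an aryl aldehyde; the new carbinol centre is racemic and is destroyed in the next step.

**Step 3**
Reactants: 7 rac-1-(4-benzyloxy-3-methoxyphenyl)prop-2-en-1-ol
Product: 8 1-(4-benzyloxy-3-methoxyphenyl)prop-2-en-1-one
Conditions: activated MnO2 (excess), CH2Cl2, rt; used without storage
Reagents that add atoms: none
Why: MnO2 oxidation of a doubly activated (allylic and benzylic) alcohol should give the aryl vinyl ketone under neutral conditions that leave the benzyl ether untouched.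

**Step 4**
Reactants: 4 (S)-undec-1-en-4-ol; 8 1-(4-benzyloxy-3-methoxyphenyl)prop-2-en-1-one
Product: 9 (S,E)-1-(4-benzyloxy-3-methoxyphenyl)-5-hydroxydodec-2-en-1-one
Conditions: second-generation Grubbs catalyst RuCl2(=CHPh)(PCy3)(H2IMes) (5 mol%), vinyl ketone in twofold excess, CH2Cl2, 40 °C
Reagents that add atoms: none
Why: Olefin cross-metathesis between a terminal homoallylic alcohol and an electron-poor vinyl ketone should favour the cross product and give the conjugated E-enone, with loss of ethylene and no effect on C5.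

**Step 5**
Reactants: 9 (S,E)-1-(4-benzyloxy-3-methoxyphenyl)-5-hydroxydodec-2-en-1-one; 10 acetaldehyde
Product: 12 all-cis ethylidene acetal of (3S,5S)-1-(4-benzyloxy-3-methoxyphenyl)-3,5-dihydroxydodecan-1-one, via hemiacetal 11 (not isolated)
Conditions: Bi(NO3)3·5H2O (10 mol%), freshly distilled MeCHO in excess, CH2Cl2, rt
Reagents that add atoms: none
Why: Bi(NO3)3·5H2O (trivalent bismuth, a mild Lewis acid) lets the C5 hydroxyl of 9 add to acetaldehyde to give hemiacetal 11, whose new hydroxyl then attacks C3, the β-carbon of the activated aryl enone, and so makes the C3–O bond. The closest known reaction type is the bismuth-mediated two-component hemiacetal/oxa-conjugate addition of δ-hydroxy α,β-unsaturated ketones with alkyl aldehydes to syn-1,3-dioxanes, a relative of the base-mediated benzaldehyde addition to δ-hydroxy enoates. The one ring formed, the 1,3-dioxane O–C3–C4–C5–O–CHMe, closes in the 6-exo-trig mode. C3 is set by the existing C5 centre, because retro-Michael opening keeps the addition reversible and the material should gather in the chair that has the C5 heptyl and the C3 aroylmethyl group equatorial, the syn (3S,5S) arrangement, while the temporary acetal carbon takes its methyl equatorial since an axial 2-substituent on a 1,3-dioxane is strongly disfavoured. The step needs syn over anti selectivity and attack at C3 only; thermodynamic control in the triequatorial chair secures the first, and the second follows because direct addition of the C5 hydroxyl to C3 would close a four-membered ring, so only the hemiacetal can cyclise.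

**Step 6**
Reactants: 12 all-cis ethylidene acetal of (3S,5S)-1-(4-benzyloxy-3-methoxyphenyl)-3,5-dihydroxydodecan-1-one
Product: 15 all-cis ethylidene acetal of (3R,5S)-1-(4-hydroxy-3-methoxyphenyl)dodecane-3,5-diol, via phenol ketone 13 (not isolated), via benzylic alcohol 14 (not isolated)
Conditions: H2 (3 bar), Pd(OH)2/C, EtOH–AcOH (10:1), rt
Reagents that add atoms: none
Why: Catalytic hydrogenolysis should cleave the benzyl ether, reduce the 4-hydroxyaryl ketone to the benzylic alcohol and then hydrogenolyse that C1–O bond, which is activated by the para oxygen and the acid, while the acetal and both stereocentres are left alone.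

**Step 7**
Reactants: 15 all-cis ethylidene acetal of (3R,5S)-1-(4-hydroxy-3-methoxyphenyl)dodecane-3,5-diol
Product: 16 (3R,5S)-1-(4-hydroxy-3-methoxyphenyl)dodecane-3,5-diol
Conditions: 2 M aq. HCl, THF, 45 °C
Reagents that add atoms: none
Why: Acid-catalysed acetal hydrolysis, driven by loss of volatile acetaldehyde, breaks only the bonds to the acetal carbon, so the C3–O and C5–O bonds and their configurations are retained.

**Step 8**
Reactants: 16 (3R,5S)-1-(4-hydroxy-3-methoxyphenyl)dodecane-3,5-diol
Product: 17 (3R,5S)-1-(4-acetoxy-3-methoxyphenyl)dodecane-3,5-diyl diacetate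
Conditions: Ac2O, pyridine, DMAP (cat.), CH2Cl2, rt
Reagents that add atoms: acetic anhydride, CC(=O)OC(C)=O
Why: DMAP-catalysed acylation should esterify the phenol and both secondary alcohols without touching any C–O bond at a stereocentre.

**Step 9**
Reactants: 17 (3R,5S)-1-(4-acetoxy-3-methoxyphenyl)dodecane-3,5-diyl diacetate
Product: 18 (3R,5S)-1-(4-hydroxy-3-methoxyphenyl)dodecane-3,5-diyl diacetate (target)
Conditions: pyrrolidine (1.5 equiv), CH2Cl2, 0 °C
Reagents that add atoms: none
Why: Chemoselective aminolysis, in which the aryl acetate should react much faster than the secondary alkyl acetates because phenoxide is the better leaving group, so only the phenol is unmasked.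

**Compound list**
1 | octanal | CCCCCCCC=O | starting material
2 | (+)-B-allyldiisopinocampheylborane, allylbis[(1S,2R,3S,5S)-2,6,6-trimethylbicyclo[3.1.1]hept-3-yl]borane | C=CCB([C@H]1C[C@H]2C[C@@H]([C@@H]1C)C2(C)C)[C@H]1C[C@H]2C[C@@H]([C@@H]1C)C2(C)C | starting material
3 | (S)-undec-1-en-4-yl diisopinocampheylborinate | CCCCCCC[C@@H](CC=C)OB([C@H]1C[C@H]2C[C@@H]([C@@H]1C)C2(C)C)[C@H]1C[C@H]2C[C@@H]([C@@H]1C)C2(C)C | intermediate (not isolated)
4 | (S)-undec-1-en-4-ol | CCCCCCC[C@@H](CC=C)O | intermediate
5 | O-benzylvanillin (4-benzyloxy-3-methoxybenzaldehyde) | COc1cc(C=O)ccc1OCc1ccccc1 | starting material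
6 | vinylmagnesium bromide | C=C[Mg]Br | starting material
7 | rac-1-(4-benzyloxy-3-methoxyphenyl)prop-2-en-1-ol | C=CC(O)c1ccc(OCc2ccccc2)c(OC)c1 | intermediate
8 | 1-(4-benzyloxy-3-methoxyphenyl)prop-2-en-1-one | C=CC(=O)c1ccc(OCc2ccccc2)c(OC)c1 | intermediate
9 | (S,E)-1-(4-benzyloxy-3-methoxyphenyl)-5-hydroxydodec-2-en-1-one | CCCCCCC[C@@H](C/C=C/C(=O)c1ccc(OCc2ccccc2)c(OC)c1)O | intermediate
10 | acetaldehyde | CC=O | starting material
11 | (S,E)-1-(4-benzyloxy-3-methoxyphenyl)-5-(1-hydroxyethoxy)dodec-2-en-1-one (hemiacetal, both epimers at the hemiacetal carbon) | CCCCCCC[C@@H](C/C=C/C(=O)c1ccc(OCc2ccccc2)c(OC)c1)OC(C)O | intermediate (not isolated)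
12 | all-cis ethylidene acetal of (3S,5S)-1-(4-benzyloxy-3-methoxyphenyl)-3,5-dihydroxydodecan-1-one | CCCCCCC[C@H]1C[C@@H](CC(=O)c2ccc(OCc3ccccc3)c(OC)c2)O[C@@H](C)O1 | intermediate
13 | all-cis ethylidene acetal of (3S,5S)-3,5-dihydroxy-1-(4-hydroxy-3-methoxyphenyl)dodecan-1-one | CCCCCCC[C@H]1C[C@@H](CC(=O)c2ccc(O)c(OC)c2)O[C@@H](C)O1 | intermediate (not isolated)
14 | all-cis 3,5-O-ethylidene acetal of 1-(4-hydroxy-3-methoxyphenyl)dodecane-1,3,5-triol (ring configuration unchanged, both C1 epimers) | CCCCCCC[C@H]1C[C@@H](CC(O)c2ccc(O)c(OC)c2)O[C@@H](C)O1 | intermediate (not isolated)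
15 | all-cis ethylidene acetal of (3R,5S)-1-(4-hydroxy-3-methoxyphenyl)dodecane-3,5-diol | CCCCCCC[C@H]1C[C@@H](CCc2ccc(O)c(OC)c2)O[C@@H](C)O1 | intermediate
16 | (3R,5S)-1-(4-hydroxy-3-methoxyphenyl)dodecane-3,5-diol | CCCCCCC[C@@H](C[C@@H](CCc1ccc(O)c(OC)c1)O)O | intermediate
17 | (3R,5S)-1-(4-acetoxy-3-methoxyphenyl)dodecane-3,5-diyl diacetate | CCCCCCC[C@@H](C[C@@H](CCc1ccc(OC(C)=O)c(OC)c1)OC(C)=O)OC(C)=O | intermediate
18 | (3R,5S)-1-(4-hydroxy-3-methoxyphenyl)dodecane-3,5-diyl diacetate | CCCCCCC[C@@H](C[C@@H](CCc1ccc(O)c(OC)c1)OC(C)=O)OC(C)=O | target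

**Totals**
Total step count: 9. Longest linear sequence: 8 steps (steps 2 to 9, from O-benzylvanillin).

**Steps most likely to fail**

1. Step 5. The hydroxy enone may dehydrate to the dienone under the Lewis acid, acetaldehyde may self-condense, or the retro-Michael equilibration may be too slow, which would lower conversion and the syn selectivity. The fallback sets out from 4 and comes back at 16. Cross-metathesis of 4 with N-methoxy-N-methylacrylamide (second-generation Grubbs catalyst, CH2Cl2, 40 °C) would give (S,E)-5-hydroxy-N-methoxy-N-methyldodec-2-enamide F1. Benzaldehyde with catalytic KOtBu in THF at 0 °C (base-mediated hemiacetal alkoxide conjugate addition) would then give the all-cis benzylidene acetal of (3S,5S)-3,5-dihydroxy-N-methoxy-N-methyldodecanamide F2. (4-Benzyloxy-3-methoxyphenyl)magnesium bromide F3, made from 1-(benzyloxy)-4-bromo-2-methoxybenzene and Mg in THF, would convert this Weinreb amide into the all-cis benzylidene acetal of (3S,5S)-1-(4-benzyloxy-3-methoxyphenyl)-3,5-dihydroxydodecan-1-one F4. H2 over Pd(OH)2/C in EtOH–AcOH would remove the benzylidene acetal, the benzyl ether and the C1 carbonyl oxygen in one operation and give triol 16.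

2. Step 6. The β-alkoxy ketone may open by retro-oxa-Michael reaction before the carbonyl is reduced, and the enone so formed would be hydrogenated with loss of the C3 oxygen; the reduction may also stall at the benzylic alcohol. The fallback sets out from 12 and comes back at 15. Condensation of 12 with p-toluenesulfonylhydrazide in EtOH would give N'-[1-(4-benzyloxy-3-methoxyphenyl)-2-(all-cis-6-heptyl-2-methyl-1,3-dioxan-4-yl)ethylidene]-4-methylbenzenesulfonohydrazide F5. Reduction with catecholborane in CHCl3 at 0 °C, then NaOAc·3H2O at reflux, would expel sulfinate and N2 and leave the all-cis ethylidene acetal of (3R,5S)-1-(4-benzyloxy-3-methoxyphenyl)dodecane-3,5-diol F6, with C1 as CH2 and no acid or hydrogenation involved. Neutral hydrogenolysis (H2, Pd/C, EtOAc, rt) would then remove only the benzyl group and give 15.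

3. Step 4. The electron-poor aryl vinyl ketone may polymerise or dimerise, and the catalyst may decompose before cross-coupling is complete. The fallback sets out from 4 and 7 and comes back at 9. Cross-metathesis of 4 with the allylic alcohol 7, which does not polymerise, using the same ruthenium catalyst, would give (2E,5S)-1-(4-benzyloxy-3-methoxyphenyl)dodec-2-ene-1,5-diol F7 as a mixture of C1 epimers. MnO2 in CH2Cl2 at rt would then oxidise only the allylic benzylic carbinol, leave the saturated C5 alcohol, and give 9.

**Further compounds**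
F1 | step 5 | (S,E)-5-hydroxy-N-methoxy-N-methyldodec-2-enamide | CCCCCCC[C@@H](C/C=C/C(=O)N(C)OC)O
F2 | step 5 | all-cis benzylidene acetal of (3S,5S)-3,5-dihydroxy-N-methoxy-N-methyldodecanamide | CCCCCCC[C@H]1C[C@@H](CC(=O)N(C)OC)O[C@@H](c2ccccc2)O1
F3 | step 5 | (4-benzyloxy-3-methoxyphenyl)magnesium bromide | COc1cc([Mg]Br)ccc1OCc1ccccc1
F4 | step 5 | all-cis benzylidene acetal of (3S,5S)-1-(4-benzyloxy-3-methoxyphenyl)-3,5-dihydroxydodecan-1-one | CCCCCCC[C@H]1C[C@@H](CC(=O)c2ccc(OCc3ccccc3)c(OC)c2)O[C@@H](c2ccccc2)O1
F5 | step 6 | N'-[1-(4-benzyloxy-3-methoxyphenyl)-2-(all-cis-6-heptyl-2-methyl-1,3-dioxan-4-yl)ethylidene]-4-methylbenzenesulfonohydrazide | CCCCCCC[C@H]1C[C@@H](CC(=NNS(=O)(=O)c2ccc(C)cc2)c2ccc(OCc3ccccc3)c(OC)c2)O[C@@H](C)O1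
F6 | step 6 | all-cis ethylidene acetal of (3R,5S)-1-(4-benzyloxy-3-methoxyphenyl)dodecane-3,5-diol | CCCCCCC[C@H]1C[C@@H](CCc2ccc(OCc3ccccc3)c(OC)c2)O[C@@H](C)O1
F7 | step 4 | (2E,5S)-1-(4-benzyloxy-3-methoxyphenyl)dodec-2-ene-1,5-diol (C1 epimers) | CCCCCCC[C@@H](C/C=C/C(O)c1ccc(OCc2ccccc2)c(OC)c1)O
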